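**Retrosynthetic overview**

- The route rests on the syn (threo) 1,2-dioxygenated pair C7/C8 with C9 as a CH2OH that a vinyl group can carry. C7 is the benzylic carbinol on ring A (the 4-hydroxy-3-methoxyphenyl ring). C8 is the carbon bound to the ether oxygen of ring B (the 2,6-dimethoxyphenoxy ring that carries the E-hydroxypropenyl chain).
- Late stage: the phenol is freed from its silyl ether, the allylic alcohol comes from a cinnamate (i-Bu2AlH), the cinnamate from the ring B aldehyde (Wittig), and that aldehyde from a dioxolane.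
- C9–OH comes from a vinyl group (OsO4/NaIO4, then NaBH4).
- Key disconnection C7–C8: a (Z)-γ-aryloxyallyl-diisopinocampheylborane, made from allyl ether 4, adds to silyl-protected vanillin 6 and sets both stereocentres.
- No ring is formed: ring A is bought as vanillin and ring B as syringaldehyde.

Key step: step 4

Assumption: the borane reagent made from (+)-α-pinene, (−)-Ipc2BOMe, SMILES COB([C@@H]1C[C@@H]2C[C@H]([C@H]1C)C2(C)C)[C@@H]1C[C@@H]2C[C@H]([C@H]1C)C2(C)C, delivers its allyl unit to the Si face of an aldehyde, as in the parent allyl- and γ-alkoxyallylborations; for aldehyde 6 this gives 7R.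

Remark: the ring B aldehyde travels as its 1,3-dioxolane, because it must pass sec-BuLi, BF3·OEt2 and buffered aqueous periodate unchanged. C8 is α to a carbonyl only in aldehyde 13, which is reduced at once.

**Route**

Step 1
Reactants: 1 syringaldehyde; 2 allyl bromide
Product: 3 4-(allyloxy)-3,5-dimethoxybenzaldehyde
Conditions: K2CO3, DMF, 60 °C
Reagents that add atoms: none
Why: Williamson ether synthesis: the phenoxide of 1 displaces bromide from 2 (SN2), and only O-alkylation is open because both ortho positions carry methoxy groups.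

Step 2
Reactants: 3 4-(allyloxy)-3,5-dimethoxybenzaldehyde
Product: 4 2-[4-(allyloxy)-3,5-dimethoxyphenyl]-1,3-dioxolane
Conditions: HOCH2CH2OH, p-TsOH·H2O (cat.), toluene, reflux, Dean–Stark
Reagents that add atoms: ethane-1,2-diol, OCCO
Why: Acid-catalysed acetalisation driven by azeotropic removal of water; the aryl allyl ether should not rearrange at this temperature because both ortho positions and the para position are substituted.

Step 3
Reactants: 5 vanillin
Product: 6 3-methoxy-4-(triisopropylsilyloxy)benzaldehyde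
Conditions: TIPSCl, imidazole, DMF, rt
Reagents that add atoms: triisopropylsilyl chloride, CC(C)[Si](Cl)(C(C)C)C(C)C
Why: Imidazole-promoted silylation of the phenol; the bulky aryl silyl ether should withstand the amine work-up of step 4, NaBH4, dilute acid and i-Bu2AlH, and is removed by fluoride at the end.

Step 4
Reactants: 4 2-[4-(allyloxy)-3,5-dimethoxyphenyl]-1,3-dioxolane (slight excess); 6 3-methoxy-4-(triisopropylsilyloxy)benzaldehyde
Product: 11 (1R,2R)-2-[4-(1,3-dioxolan-2-yl)-2,6-dimethoxyphenoxy]-1-[3-methoxy-4-(triisopropylsilyloxy)phenyl]but-3-en-1-ol, via allyllithium 7 (not isolated), via lithium borate 8 (not isolated), via allylborane 9 (not isolated), via borinate ester 10 (not isolated)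
Conditions: sec-BuLi, THF, −78 °C; (−)-Ipc2BOMe, −78 °C; BF3·OEt2 (1 equiv per boron), then 6, −78 °C → rt; H2NCH2CH2OH work-up
Reagents that add atoms: none
Why: sec-BuLi removes an α-oxy allylic proton of 4 to give the oxygen-chelated Z allyl anion 7, which the borinate captures at its far (γ) terminus as ate complex 8; BF3·OEt2 then abstracts methoxide and frees the (Z)-γ-aryloxyallylborane 9. Borane 9 adds to aldehyde 6 through a closed six-membered chair transition state with allylic transposition, so the C7–C8 bond forms at the oxygen-bearing carbon; this is the Brown γ-alkoxyallylboration, known for alkoxy- and aryloxyallyl reagents. No ring is closed. The Z geometry of 9 places the aryloxy group axial in the chair and so fixes the syn (threo) relation of C7–OH and C8–OAr, while the isopinocampheyl groups from (+)-α-pinene direct attack to the Si face of 6, giving 7R and with it 8R. The step needs α-allylic rather than ring lithiation, boron capture at the unsubstituted terminus, and an acetal that survives the Lewis acid. These are secured by the absence of any ring hydrogen ortho to the ether oxygen of ring B, by the bulk of the Ipc2B group, and by the cyclic acetal together with only one equivalent of BF3·OEt2 at −78 °C, which the methoxide consumes.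

Step 5
Reactants: 11 (1R,2R)-2-[4-(1,3-dioxolan-2-yl)-2,6-dimethoxyphenoxy]-1-[3-methoxy-4-(triisopropylsilyloxy)phenyl]but-3-en-1-ol
Product: 14 (1R,2R)-2-[4-(1,3-dioxolan-2-yl)-2,6-dimethoxyphenoxy]-1-[3-methoxy-4-(triisopropylsilyloxy)phenyl]propane-1,3-diol, via triol 12 (not isolated), via hydroxy aldehyde 13 (not isolated)
Conditions: OsO4 (cat.), NaIO4, 2,6-lutidine, dioxane–H2O, rt; extraction; NaBH4, MeOH, 0 °C
Reagents that add atoms: osmium tetroxide (oxygen donor, turned over by periodate), O=[Os](=O)(=O)=O; sodium periodate, [Na+].[O-]I(=O)(=O)=O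
Why: Lemieux–Johnson oxidation (OsO4 dihydroxylation, then periodate glycol cleavage) removes the terminal CH2 as formaldehyde and NaBH4 reduces aldehyde 13 at once; the lutidine buffer keeps the acetal intact and the α-aryloxy aldehyde away from base, so C8 should keep its configuration and C7 is not touched.

Step 6
Reactants: 14 (1R,2R)-2-[4-(1,3-dioxolan-2-yl)-2,6-dimethoxyphenoxy]-1-[3-methoxy-4-(triisopropylsilyloxy)phenyl]propane-1,3-diol
Product: 15 4-({(1R,2R)-1,3-dihydroxy-1-[3-methoxy-4-(triisopropylsilyloxy)phenyl]propan-2-yl}oxy)-3,5-dimethoxybenzaldehyde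
Conditions: HCl (0.5 M aq), THF, rt
Reagents that add atoms: water, O
Why: Acid-catalysed acetal hydrolysis; the aryl dioxolane ionises readily in dilute acid, whereas C7–OH should not, because the neighbouring C8 aryloxy group destabilises the benzylic cation, and the aryl triisopropylsilyl ether is stable to dilute aqueous acid.

Step 7
Reactants: 15 4-({(1R,2R)-1,3-dihydroxy-1-[3-methoxy-4-(triisopropylsilyloxy)phenyl]propan-2-yl}oxy)-3,5-dimethoxybenzaldehyde
Product: 16 ethyl (E)-3-[4-({(1R,2R)-1,3-dihydroxy-1-[3-methoxy-4-(triisopropylsilyloxy)phenyl]propan-2-yl}oxy)-3,5-dimethoxyphenyl]prop-2-enoate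
Conditions: Ph3P=CHCO2Et, toluene, 80 °C
Reagents that add atoms: ethyl (triphenylphosphoranylidene)acetate, CCOC(=O)C=P(c1ccccc1)(c1ccccc1)c1ccccc1
Why: Wittig olefination with a stabilised ylide, which reacts only with the aldehyde, tolerates the two free hydroxyls and should give the E cinnamate.

Step 8
Reactants: 16 ethyl (E)-3-[4-({(1R,2R)-1,3-dihydroxy-1-[3-methoxy-4-(triisopropylsilyloxy)phenyl]propan-2-yl}oxy)-3,5-dimethoxyphenyl]prop-2-enoate
Product: 18 (1R,2R)-2-{4-[(E)-3-hydroxyprop-1-enyl]-2,6-dimethoxyphenoxy}-1-[3-methoxy-4-(triisopropylsilyloxy)phenyl]propane-1,3-diol, via enal 17 (not isolated)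
Conditions: i-Bu2AlH (excess), CH2Cl2–THF, −78 → 0 °C; aq. potassium sodium tartrate
Reagents that add atoms: none
Why: Ester reduction with diisobutylaluminium hydride by 1,2-hydride delivery through enal 17 to the E allylic alcohol; two equivalents are consumed by the hydroxyls, and the conjugated double bond and the aryl silyl ether should be left alone at low temperature.

Step 9
Reactants: 18 (1R,2R)-2-{4-[(E)-3-hydroxyprop-1-enyl]-2,6-dimethoxyphenoxy}-1-[3-methoxy-4-(triisopropylsilyloxy)phenyl]propane-1,3-diol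
Product: 19 (1R,2R)-1-(4-hydroxy-3-methoxyphenyl)-2-{4-[(E)-3-hydroxyprop-1-enyl]-2,6-dimethoxyphenoxy}propane-1,3-diol
Conditions: n-Bu4NF, AcOH, THF, 0 °C
Reagents that add atoms: none
Why: Fluoride-induced desilylation of the aryl silyl ether; the acetic acid buffer keeps the freed phenol protonated, so no quinone methide should form from the para-hydroxybenzylic alcohol and C7 keeps its configuration.

**Compound list**

1 | syringaldehyde | COc1cc(C=O)cc(OC)c1O | starting material
2 | allyl bromide | C=CCBr | starting material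
3 | 4-(allyloxy)-3,5-dimethoxybenzaldehyde | C=CCOc1c(OC)cc(C=O)cc1OC | intermediate
4 | 2-[4-(allyloxy)-3,5-dimethoxyphenyl]-1,3-dioxolane | C=CCOc1c(OC)cc(C2OCCO2)cc1OC | intermediate
5 | vanillin | COc1cc(C=O)ccc1O | starting material
6 | 3-methoxy-4-(triisopropylsilyloxy)benzaldehyde | COc1cc(C=O)ccc1O[Si](C(C)C)(C(C)C)C(C)C | intermediate
7 | 1-[4-(1,3-dioxolan-2-yl)-2,6-dimethoxyphenoxy]allyllithium (oxygen-chelated Z allyl anion) | [Li]C(C=C)Oc1c(OC)cc(C2OCCO2)cc1OC | intermediate
8 | lithium {(Z)-3-[4-(1,3-dioxolan-2-yl)-2,6-dimethoxyphenoxy]allyl}(methoxy)diisopinocampheylborate | [Li+].CO[B-](C/C=C\Oc1c(OC)cc(C2OCCO2)cc1OC)([C@@H]1C[C@@H]2C[C@H]([C@H]1C)C2(C)C)[C@@H]1C[C@@H]2C[C@H]([C@H]1C)C2(C)C | intermediate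
9 | {(Z)-3-[4-(1,3-dioxolan-2-yl)-2,6-dimethoxyphenoxy]allyl}diisopinocampheylborane | C(/C=C\Oc1c(OC)cc(C2OCCO2)cc1OC)B([C@@H]1C[C@@H]2C[C@H]([C@H]1C)C2(C)C)[C@@H]1C[C@@H]2C[C@H]([C@H]1C)C2(C)C | intermediate
10 | diisopinocampheylborinate ester of 11 (boron on the C7 oxygen) | COc1cc([C@@H](OB([C@@H]4C[C@@H]5C[C@H]([C@H]4C)C5(C)C)[C@@H]4C[C@@H]5C[C@H]([C@H]4C)C5(C)C)[C@@H](C=C)Oc2c(OC)cc(C3OCCO3)cc2OC)ccc1O[Si](C(C)C)(C(C)C)C(C)C | intermediate
11 | (1R,2R)-2-[4-(1,3-dioxolan-2-yl)-2,6-dimethoxyphenoxy]-1-[3-methoxy-4-(triisopropylsilyloxy)phenyl]but-3-en-1-ol | COc1cc([C@@H](O)[C@@H](C=C)Oc2c(OC)cc(C3OCCO3)cc2OC)ccc1O[Si](C(C)C)(C(C)C)C(C)C | intermediate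
12 | (3S,4R)-3-[4-(1,3-dioxolan-2-yl)-2,6-dimethoxyphenoxy]-4-[3-methoxy-4-(triisopropylsilyloxy)phenyl]butane-1,2,4-triol (both C2 epimers) | COc1cc([C@@H](O)[C@@H](C(O)CO)Oc2c(OC)cc(C3OCCO3)cc2OC)ccc1O[Si](C(C)C)(C(C)C)C(C)C | intermediate
13 | (2S,3R)-2-[4-(1,3-dioxolan-2-yl)-2,6-dimethoxyphenoxy]-3-hydroxy-3-[3-methoxy-4-(triisopropylsilyloxy)phenyl]propanal | COc1cc([C@@H](O)[C@@H](C=O)Oc2c(OC)cc(C3OCCO3)cc2OC)ccc1O[Si](C(C)C)(C(C)C)C(C)C | intermediate
14 | (1R,2R)-2-[4-(1,3-dioxolan-2-yl)-2,6-dimethoxyphenoxy]-1-[3-methoxy-4-(triisopropylsilyloxy)phenyl]propane-1,3-diol | COc1cc([C@@H](O)[C@@H](CO)Oc2c(OC)cc(C3OCCO3)cc2OC)ccc1O[Si](C(C)C)(C(C)C)C(C)C | intermediate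
15 | 4-({(1R,2R)-1,3-dihydroxy-1-[3-methoxy-4-(triisopropylsilyloxy)phenyl]propan-2-yl}oxy)-3,5-dimethoxybenzaldehyde | COc1cc([C@@H](O)[C@@H](CO)Oc2c(OC)cc(C=O)cc2OC)ccc1O[Si](C(C)C)(C(C)C)C(C)C | intermediate
16 | ethyl (E)-3-[4-({(1R,2R)-1,3-dihydroxy-1-[3-methoxy-4-(triisopropylsilyloxy)phenyl]propan-2-yl}oxy)-3,5-dimethoxyphenyl]prop-2-enoate | COc1cc([C@@H](O)[C@@H](CO)Oc2c(OC)cc(/C=C/C(=O)OCC)cc2OC)ccc1O[Si](C(C)C)(C(C)C)C(C)C | intermediate
17 | (E)-3-[4-({(1R,2R)-1,3-dihydroxy-1-[3-methoxy-4-(triisopropylsilyloxy)phenyl]propan-2-yl}oxy)-3,5-dimethoxyphenyl]prop-2-enal | COc1cc([C@@H](O)[C@@H](CO)Oc2c(OC)cc(/C=C/C=O)cc2OC)ccc1O[Si](C(C)C)(C(C)C)C(C)C | intermediate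
18 | (1R,2R)-2-{4-[(E)-3-hydroxyprop-1-enyl]-2,6-dimethoxyphenoxy}-1-[3-methoxy-4-(triisopropylsilyloxy)phenyl]propane-1,3-diol | COc1cc([C@@H](O)[C@@H](CO)Oc2c(OC)cc(/C=C/CO)cc2OC)ccc1O[Si](C(C)C)(C(C)C)C(C)C | intermediate
19 | (1R,2R)-1-(4-hydroxy-3-methoxyphenyl)-2-{4-[(E)-3-hydroxyprop-1-enyl]-2,6-dimethoxyphenoxy}propane-1,3-diol | COc1cc([C@@H](O)[C@@H](CO)Oc2c(OC)cc(/C=C/CO)cc2OC)ccc1O | target

**Step count**

Total: 9 steps. Longest linear sequence: 8 steps (steps 1, 2, 4, 5, 6, 7, 8, 9 from syringaldehyde).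

**Steps most likely to fail**

Step 4. Lithiation may go to the ring positions beside the acetal or to the acetal carbon instead of the allylic α-position. The acetal may be opened when BF3·OEt2 is added. The doubly ortho-substituted aryloxy group may slow the addition or erode facial and syn/anti control. The fallback is an Evans glycolate syn-aldol; it sets out from 4 and 6 and returns at 14, replacing steps 4 and 5.
- The allyl group of 4 is removed with Pd(PPh3)4 (cat.) and morpholine in THF to give 4-(1,3-dioxolan-2-yl)-2,6-dimethoxyphenol F1.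
- F1 is O-alkylated with the known (S)-4-benzyl-3-(bromoacetyl)oxazolidin-2-one and K2CO3 in acetone to give (S)-4-benzyl-3-{[4-(1,3-dioxolan-2-yl)-2,6-dimethoxyphenoxy]acetyl}oxazolidin-2-one F2.
- Bu2BOTf and i-Pr2NEt in CH2Cl2 at −78 °C should convert F2 into its (Z)-dibutylboron enolate F3.
- F3 should add to 6 through a chair transition state to give the syn aldol (S)-4-benzyl-3-{(2S,3R)-2-[4-(1,3-dioxolan-2-yl)-2,6-dimethoxyphenoxy]-3-hydroxy-3-[3-methoxy-4-(triisopropylsilyloxy)phenyl]propanoyl}oxazolidin-2-one F4.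
- LiBH4 in THF–MeOH at 0 °C cleaves the auxiliary reductively and should give diol 14.

Step 5. The transient β-hydroxy-α-aryloxy aldehyde may undergo retro-aldol cleavage or epimerise at C8 before it is reduced. The fallback blocks the β-hydroxyl; it sets out from 11 and returns at 15.
- C7–OH is capped (TESCl, imidazole, DMF) as the C7 triethylsilyl ether of 11 F5, so that no β-alkoxide can form.
- The same OsO4/NaIO4 cleavage gives (2S,3R)-2-[4-(1,3-dioxolan-2-yl)-2,6-dimethoxyphenoxy]-3-[3-methoxy-4-(triisopropylsilyloxy)phenyl]-3-(triethylsilyloxy)propanal F6.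
- NaBH4 reduces F6 to (2R,3R)-2-[4-(1,3-dioxolan-2-yl)-2,6-dimethoxyphenoxy]-3-[3-methoxy-4-(triisopropylsilyloxy)phenyl]-3-(triethylsilyloxy)propan-1-ol F7; a silyl shift from C7 to C9 oxygen would be harmless.
- Aqueous HCl in THF then removes the triethylsilyl ether together with the dioxolane and gives 15 directly.

Step 8. Hydride delivery may stall when the aluminium alkoxides of the diol precipitate, and 1,4-reduction or attack at the aryl silyl ether may compete. The fallback avoids the ester and the aluminium reagent; it sets out from 15 and returns at 18. Wittig reaction of 15 with (triphenylphosphoranylidene)acetaldehyde in toluene at 80 °C gives enal 17, here isolated. Luche reduction (NaBH4, CeCl3·7H2O, MeOH, 0 °C) should then give 18 by 1,2-reduction.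

**Further compounds**

F1 | step 4 | 4-(1,3-dioxolan-2-yl)-2,6-dimethoxyphenol | COc1cc(C2OCCO2)cc(OC)c1O
F2 | step 4 | (S)-4-benzyl-3-{[4-(1,3-dioxolan-2-yl)-2,6-dimethoxyphenoxy]acetyl}oxazolidin-2-one | O=C1OC[C@H](Cc2ccccc2)N1C(=O)COc1c(OC)cc(C2OCCO2)cc1OC
F3 | step 4 | (Z)-dibutylboron enolate of F2 | CCCCB(CCCC)O/C(=C\Oc1c(OC)cc(C2OCCO2)cc1OC)N1C(=O)OC[C@@H]1Cc1ccccc1
F4 | step 4 | (S)-4-benzyl-3-{(2S,3R)-2-[4-(1,3-dioxolan-2-yl)-2,6-dimethoxyphenoxy]-3-hydroxy-3-[3-methoxy-4-(triisopropylsilyloxy)phenyl]propanoyl}oxazolidin-2-one | COc1cc([C@@H](O)[C@@H](C(=O)N3[C@@H](Cc4ccccc4)COC3=O)Oc2c(OC)cc(C5OCCO5)cc2OC)ccc1O[Si](C(C)C)(C(C)C)C(C)C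
F5 | step 5 | C7 triethylsilyl ether of 11 | COc1cc([C@@H](O[Si](CC)(CC)CC)[C@@H](C=C)Oc2c(OC)cc(C3OCCO3)cc2OC)ccc1O[Si](C(C)C)(C(C)C)C(C)C
F6 | step 5 | (2S,3R)-2-[4-(1,3-dioxolan-2-yl)-2,6-dimethoxyphenoxy]-3-[3-methoxy-4-(triisopropylsilyloxy)phenyl]-3-(triethylsilyloxy)propanal | COc1cc([C@@H](O[Si](CC)(CC)CC)[C@@H](C=O)Oc2c(OC)cc(C3OCCO3)cc2OC)ccc1O[Si](C(C)C)(C(C)C)C(C)C
F7 | step 5 | (2R,3R)-2-[4-(1,3-dioxolan-2-yl)-2,6-dimethoxyphenoxy]-3-[3-methoxy-4-(triisopropylsilyloxy)phenyl]-3-(triethylsilyloxy)propan-1-ol | COc1cc([C@@H](O[Si](CC)(CC)CC)[C@@H](CO)Oc2c(OC)cc(C3OCCO3)cc2OC)ccc1O[Si](C(C)C)(C(C)C)C(C)C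
F0 | step 8 | none | none
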